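**Retrosynthetic overview**
1. The target comes from carbinol 8 by one Pd/C hydrogenation that saturates the alkyne, removes both O-benzyl groups and hydrogenolyses the benzhydrylic C–OH.
2. The diarylmethane C–C bond is cut to aldehyde 5 plus aryl Grignard reagent 6.
3. The bibenzyl C–C bond is cut to aryl triflate 3 plus alkyne 4 (Sonogashira).
4. The ring-B substitution pattern is bought in with 2,4-dihydroxy-6-methoxybenzaldehyde: the para OH is benzylated selectively and the chelated ortho OH becomes the triflate.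
5. No ring is formed; all three benzene rings are purchased.

Assumption: the target has no stereocentre (achiral), so no asymmetric step is needed; the one stereocentre made on the way (7, 8, 9) is racemic and is erased in step 5.

**Route**

Step 1
Reactants: 1 2,4-dihydroxy-6-methoxybenzaldehyde
Product: 2 4-(benzyloxy)-2-hydroxy-6-methoxybenzaldehyde
Conditions: BnBr (1.05 equiv), K2CO3 (1.1 equiv), acetone, rt to 45 °C
Reagents that add atoms: benzyl bromide, BrCc1ccccc1
Why: Williamson ether synthesis in which the 4-OH (para to CHO, more acidic, not hydrogen-bonded) is alkylated selectively while the 2-OH stays locked in its hydrogen bond to the aldehyde.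

Step 2
Reactants: 2 4-(benzyloxy)-2-hydroxy-6-methoxybenzaldehyde
Product: 3 5-(benzyloxy)-2-formyl-3-methoxyphenyl trifluoromethanesulfonate
Conditions: Tf2O (1.2 equiv), pyridine (3 equiv), CH2Cl2, 0 °C to rt
Reagents that add atoms: trifluoromethanesulfonic anhydride, O=S(=O)(OS(=O)(=O)C(F)(F)F)C(F)(F)F
Why: O-triflation of the remaining phenol turns it into a cross-coupling handle, and the aldehyde and the ethers are inert to Tf2O/pyridine.

Step 3
Reactants: 3 5-(benzyloxy)-2-formyl-3-methoxyphenyl trifluoromethanesulfonate; 4 1-ethynyl-3-methoxybenzene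
Product: 5 4-(benzyloxy)-2-methoxy-6-[(3-methoxyphenyl)ethynyl]benzaldehyde
Conditions: PdCl2(PPh3)2 (5 mol %), CuI (10 mol %), Et3N (3 equiv), DMF, 65 °C
Reagents that add atoms: none
Why: Sonogashira coupling, in which the triflate (activated by the ortho formyl group and meta to both alkoxy groups) undergoes oxidative addition and couples with the copper acetylide of 4 without touching the aldehyde or the ethers.

Step 4
Reactants: 5 4-(benzyloxy)-2-methoxy-6-[(3-methoxyphenyl)ethynyl]benzaldehyde; 6 [4-(benzyloxy)phenyl]magnesium bromide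
Product: 8 rac-[4-(benzyloxy)-2-methoxy-6-[(3-methoxyphenyl)ethynyl]phenyl][4-(benzyloxy)phenyl]methanol, via bromomagnesium alkoxide 7 (not isolated)
Conditions: 6 (1.3 equiv, 1.0 M in THF), THF, −78 to 0 °C; then sat. aq NH4Cl
Reagents that add atoms: none
Why: Grignard 1,2-addition of the aryl nucleophile to the aldehyde gives the diaryl carbinol; the new stereocentre forms without control (racemate), which does not matter because step 5 removes it.

Step 5
Reactants: 8 rac-[4-(benzyloxy)-2-methoxy-6-[(3-methoxyphenyl)ethynyl]phenyl][4-(benzyloxy)phenyl]methanol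
Product: 10 4-[(4-hydroxyphenyl)methyl]-3-methoxy-5-[2-(3-methoxyphenyl)ethyl]phenol, via saturated triol carbinol 9 (not isolated)
Conditions: H2 (1 atm), 10% Pd/C, EtOAc–EtOH, rt; then cat. HCl, H2 (3 atm), rt
Reagents that add atoms: none
Why: Catalytic hydrogenation and hydrogenolysis over Pd/C first saturates the alkyne and cleaves both benzyl ethers, then with acid hydrogenolyses the benzhydrylic C–OH flanked by two electron-rich rings, which erases the stereocentre while the aryl methyl ethers survive.

**Compound list**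
1 | 2,4-dihydroxy-6-methoxybenzaldehyde | COc1cc(O)cc(O)c1C=O | starting material
2 | 4-(benzyloxy)-2-hydroxy-6-methoxybenzaldehyde | COc1cc(OCc2ccccc2)cc(O)c1C=O | intermediate
3 | 5-(benzyloxy)-2-formyl-3-methoxyphenyl trifluoromethanesulfonate | COc1cc(OCc2ccccc2)cc(OS(=O)(=O)C(F)(F)F)c1C=O | intermediate
4 | 1-ethynyl-3-methoxybenzene (3-ethynylanisole) | C#Cc1cccc(OC)c1 | starting material
5 | 4-(benzyloxy)-2-methoxy-6-[(3-methoxyphenyl)ethynyl]benzaldehyde | COc1cccc(C#Cc2cc(OCc3ccccc3)cc(OC)c2C=O)c1 | intermediate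
6 | [4-(benzyloxy)phenyl]magnesium bromide (1.0 M in THF) | Br[Mg]c1ccc(OCc2ccccc2)cc1 | starting material
7 | bromomagnesium alkoxide of 8 (racemic, not isolated) | COc1cccc(C#Cc2cc(OCc3ccccc3)cc(OC)c2C(O[Mg]Br)c2ccc(OCc3ccccc3)cc2)c1 | intermediate
8 | rac-[4-(benzyloxy)-2-methoxy-6-[(3-methoxyphenyl)ethynyl]phenyl][4-(benzyloxy)phenyl]methanol | COc1cccc(C#Cc2cc(OCc3ccccc3)cc(OC)c2C(O)c2ccc(OCc3ccccc3)cc2)c1 | intermediate
9 | rac-4-[hydroxy(4-hydroxyphenyl)methyl]-3-methoxy-5-[2-(3-methoxyphenyl)ethyl]phenol (saturated triol carbinol, not isolated) | COc1cccc(CCc2cc(O)cc(OC)c2C(O)c2ccc(O)cc2)c1 | intermediate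
10 | 4-[(4-hydroxyphenyl)methyl]-3-methoxy-5-[2-(3-methoxyphenyl)ethyl]phenol (achiral) | COc1cccc(CCc2cc(O)cc(OC)c2Cc2ccc(O)cc2)c1 | target

**Totals**
Total step count: 5. Longest linear sequence: 5 (steps 1 to 5 from compound 1; 4 and 6 are purchased).

**Three steps most likely to fail, with fallbacks**

Step 3 (Sonogashira on the hindered ortho-formyl triflate; risks are triflate hydrolysis and alkyne homocoupling). The fallback sets out from 3 and comes back to the route at 9. A Mizoroki–Heck reaction of 3 with commercial 1-ethenyl-3-methoxybenzene (C=Cc1cccc(OC)c1; Pd(OAc)2, PPh3, LiCl, Et3N, DMF, 100 °C, chloride keeping the neutral pathway and the linear E product) gives (E)-4-(benzyloxy)-2-methoxy-6-[2-(3-methoxyphenyl)ethenyl]benzaldehyde F1. Addition of Grignard reagent 6 as in step 4 gives the bromomagnesium alkoxide of the stilbene carbinol F2 (not isolated), and aqueous NH4Cl then gives rac-(E)-[4-(benzyloxy)-2-methoxy-6-[2-(3-methoxyphenyl)ethenyl]phenyl][4-(benzyloxy)phenyl]methanol F3. Under the step 5 conditions F3 gives 9 and then 10.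

Step 4 (Grignard addition to the 2,6-disubstituted aldehyde; risks are low conversion, alkoxide cyclisation onto the alkyne and an acid-labile carbinol). The fallback sets out from 5 and comes back at 10; it builds the diarylmethane by an sp3–sp2 Suzuki–Miyaura coupling instead of a carbonyl addition. NaBH4 (MeOH–THF, 0 °C) reduces 5 to [4-(benzyloxy)-2-methoxy-6-[(3-methoxyphenyl)ethynyl]phenyl]methanol F4. ClCO2Me and pyridine in CH2Cl2 at 0 °C give [4-(benzyloxy)-2-methoxy-6-[(3-methoxyphenyl)ethynyl]phenyl]methyl methyl carbonate F5. Coupling with commercial [4-(benzyloxy)phenyl]boronic acid (OB(O)c1ccc(OCc2ccccc2)cc1; [Pd(allyl)Cl]2, DPPPent, K2CO3, DMF, 80 °C) gives 5-(benzyloxy)-2-[[4-(benzyloxy)phenyl]methyl]-1-methoxy-3-[(3-methoxyphenyl)ethynyl]benzene F6. Neutral hydrogenation of F6 (H2, Pd/C, EtOAc–EtOH, rt) gives 10, with no benzhydrylic C–O hydrogenolysis needed.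

Step 5 (one-pot global hydrogenation; risks are stalling at the carbinol stage or acid-induced side reactions of the benzhydryl cation). The fallback sets out from 8 and comes back at 10. It replaces the catalytic C–O hydrogenolysis by an ionic hydride transfer: neutral hydrogenation of 8 (H2, Pd/C, EtOAc–EtOH, rt) is stopped at triol 9, which is now isolated. Then Et3SiH (3 equiv) and TFA (5 equiv) in CH2Cl2 at 0 °C ionise the carbinol and reduce the cation to 10. This fallback makes no compound outside the list: none F0.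

**Further compounds**
F1 | step 3 | (E)-4-(benzyloxy)-2-methoxy-6-[2-(3-methoxyphenyl)ethenyl]benzaldehyde | COc1cccc(/C=C/c2cc(OCc3ccccc3)cc(OC)c2C=O)c1
F2 | step 3 | bromomagnesium alkoxide of the stilbene carbinol | COc1cccc(/C=C/c2cc(OCc3ccccc3)cc(OC)c2C(O[Mg]Br)c2ccc(OCc3ccccc3)cc2)c1
F3 | step 3 | rac-(E)-[4-(benzyloxy)-2-methoxy-6-[2-(3-methoxyphenyl)ethenyl]phenyl][4-(benzyloxy)phenyl]methanol | COc1cccc(/C=C/c2cc(OCc3ccccc3)cc(OC)c2C(O)c2ccc(OCc3ccccc3)cc2)c1
F4 | step 4 | [4-(benzyloxy)-2-methoxy-6-[(3-methoxyphenyl)ethynyl]phenyl]methanol | COc1cccc(C#Cc2cc(OCc3ccccc3)cc(OC)c2CO)c1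
F5 | step 4 | [4-(benzyloxy)-2-methoxy-6-[(3-methoxyphenyl)ethynyl]phenyl]methyl methyl carbonate | COc1cccc(C#Cc2cc(OCc3ccccc3)cc(OC)c2COC(=O)OC)c1
F6 | step 4 | 5-(benzyloxy)-2-[[4-(benzyloxy)phenyl]methyl]-1-methoxy-3-[(3-methoxyphenyl)ethynyl]benzene | COc1cccc(C#Cc2cc(OCc3ccccc3)cc(OC)c2Cc2ccc(OCc3ccccc3)cc2)c1
F0 | step 5 | none | none
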